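Count every amount as a fraction of the starting material charged, and start from the coupling partner. Take off the second substrate, assuming it uses coupling partner one to one, and, taking target as made one to one from coupling partner, the limiting reagent leaves a ceiling of 0.800 for target.

| setting | epsilon | zeta | flask |
|---|---|---|---|
| starting material | 0.50 M | 0.50 M | 0.50 M |
| coupling partner | 1 equiv | 0.50 equiv | 1.00 equiv |
| second substrate | 0.20 equiv | 0.20 equiv | 0.200 equiv |
| protic impurity | 0.15 M | 0.15 M | 0.150 M |
| remark | the very flask that is asked about, followed so far | run made earlier |  |
| time |  |  | 8.0 d |

| run | time / h | target / % | starting material / % |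
|---|---|---|---|
| epsilon | 12.0 | 46 | 29 |
| epsilon | 20.0 | 50 | 18 |
| epsilon | 30.0 | 52 | 14 |
| epsilon | 60.0 | 56 | 6 |
| epsilon | 96.0 | 56 | 6 |
| epsilon | 144 | 58 | 1 |
| zeta | 0.833 | 11 | 92 |
| zeta | 1.50 | 15 | 86 |
| zeta | 2.50 | 13 | 80 |
| zeta | 3.00 | 17 | 76 |
| zeta | 4.00 | 18 | 71 |
| zeta | 5.00 | 17 | 70 |

(readings scatter by 1.5 percentage points)
1. target, in percent of the starting material first charged, at 8.0 d
2. which option adds most target ("none" when 2 percentage points or less is all one gets) (red / violet / green / blue / none)
3. target present, with what was taken out counted in, in percent of the starting material first charged, after red
4. target present, with what was taken out counted in, in percent of the starting material first charged, after violet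
- target taken out counts as made
- additions bring no volume worth counting
- red: at 8.0 d add coupling partner, 100% of the amount charged, then wait 2.5 d
- violet: change nothing and wait 2.5 d more
- green: at 8.0 d add starting material, 50.0% of the amount charged, then wait 2.5 d
- blue: at 8.0 d take out 90% of the target then present, then wait 2.5 d

Use that ceiling as the crude upper bound, then tighten it with the epsilon flask, which is the asked flask. At 144 h it read 58% target with 1% starting material left. Add both to two standard deviations for an upper bound of 62.0%, lower than the ceiling, and subtract the scatter from the target for a lower bound of 55.0%.

Now divide that target reading by the ceiling to get the target share, the part of what the ceiling allows that stands as target: 0.725. The zeta run suggests that the rest may not be lost at once: it read 11% target for 8.00% starting material gone at 0.833 h, but 17% for 30.0% at 5.00 h. If the rest stands in balance with target, taking out a part of the target refills it by that part times one minus the target share, which for blue is 14 percentage points; if the rest is lost for good, blue adds nothing.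

The forecast gives 58.5%, below the upper bound and above the lower one, with 59.8% after red and 59% after violet. It chooses none, “since nothing suggests reversibility”, and there my reckoning parts from it.

The flask gives 57.4%, inside the bracket, with 58.3% after red and 57.5% after violet, and blue adds 14 points, more than any other option.

    second substrate + coupling partner → second product (k = 6.00 L mol⁻¹ h⁻¹)
    starting material + coupling partner → target (k = 0.510 L mol⁻¹ h⁻¹)
    starting material + protic impurity → quenched substrate (k = 0.140 L mol⁻¹ h⁻¹)
    target ⇌ isomer of the product (K = 0.370, k = 0.130 h⁻¹)

Isomer of the product stands at 21.2% beside the target, and the pair relaxes with a half-life of 1.44 h, shorter than the wait of 2.5 d. Apply the target share to 57.4% and the refill for blue comes to 14 points. Apply it to the neighbour charged with 1.70 equiv of coupling partner, whose target and isomer of the product together make 93.0%, and it gives 67.5% target, where that flask holds 67.9%.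

The earlier runs and the new flask are simulated with made-up constants, noise included.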